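The ratio to carry is product standing over starting material gone. In the maple run at 20.0 s it reads 62.2%, the product share (the selectivity). By that reading, a molecule leaving starting material in the maple run had about that chance of standing as product. The two columns fall short of the charge by 8.2 percentage points, and that gap is where the rest stood, unseen.

- maple: starting material 0.15 M; run made earlier
- flask: starting material 0.10 M; time 3.0 min

maple run (percent of the starting material charged)

| time / s | starting material / % | product / % |
|---|---|---|
| 10.0 | 88.3 | 7.7 |
| 12.0 | 85.4 | 8.8 |
| 15.0 | 82.5 | 10.2 |
| 20.0 | 78.3 | 13.5 |

(readings scatter by 0.5 percentage points)

- why nothing more happens at 3.0 min, or that something still does (all of the starting material has reacted / it is still moving / forward and back rates have come level)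
- part of the starting material gone at 3.0 min
- the product standing at 3.0 min, as a percentage of the starting material charged

- the numbers in the tables scatter with a standard deviation of 0.5 percentage points
- what has gone from starting material into another species counts as reacted, even if it can come back
- the reaction counts as stopped when no species that holds the starting material changes by six tenths of a point or more over the second half of the time

You can reckon the flask this way. The maple loss gives a first-order clock of 0.734 min⁻¹, which puts conversion at 88.9% by 3.0 min, with 11.1% still to go, so I would call it still moving. The share held fixed then makes product 55.3%.

The forecast says it is still moving, with conversion 67% (52% to 88%) and product 62% (44% to 82%). It puts “a reversible side reservoir” beside the product. Its conversion stands lower than my reckoning, and its product stands higher than mine.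

The flask gives: it is still moving, conversion 75.1%, product 63.1%.

    starting material ⇌ product + by-product (K = 1.80 M, k = 0.00750 s⁻¹)
    starting material ⇌ dormant form (K = 0.360, k = 0.00580 s⁻¹)

In the flask at 3.0 min the share stands at 84.0%, more than the 62.2% read in the maple run at 20.0 s. Dormant form, which counts as reacted, fell from 15.8% at 1.50 min to 12.0% at 3.00 min, while product rose from 42.6% to 63.1%; the scheme lets a molecule come back to the fork. Read the same flask at 50 s and the reckoning gives conversion 45.7% and product 28.4%. That flask stands at conversion 42.7% and product 28.2%, a share of 66.0%.

The readings stem from a simulated flask with constants of no real substance; the scatter is artificial.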